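The route rests on making the C11–C1 bond last among the skeletal bonds. Iron-hydride hydrogen-atom transfer to an isopropenyl group on C10 gives the tertiary C11 radical, which adds 7-endo to C1 of an (E)-β-(4-methoxybenzyloxy) enone on C4: one step joins the gem-dimethyl quaternary C11 to oxygenated C1, closes the seven-membered ring and sets C1. It exploits the cis-1,3 hold of both chains on the cyclobutane C4–C5–C10–C9. The precursor, a bicyclo[3.1.1]heptane from an intramolecular ketene [2+2] cycloaddition, carries the C6–C8 bridge as a saturated silyl ether, so that opening of the cyclobutylcarbinyl radical cannot give an allylic or α-keto radical; the enone is unveiled in the last step.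

Key step: step 18

Remark (numbering assumed): ring atoms are numbered as in the target, C1–C3 (oxygenated), C4 (quaternary, methyl), C5 and C9 (bridgeheads), C6 (carbonyl), C7, C8 (methyl), C10, C11 (gem-dimethyl); "bridge face" is the face of the cyclobutane C4–C5–C10–C9 that carries the C6–C8 bridge, "lower face" the other one.

Step 1
Reactants: 1 1-[(tert-butyldimethylsilyl)oxy]propan-2-one; 2 diethyl {2-[methoxy(methyl)amino]-2-oxoethyl}phosphonate
Product: 3 (2E)-4-[(tert-butyldimethylsilyl)oxy]-N-methoxy-N,3-dimethylbut-2-enamide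
Conditions: NaH, THF, 0 °C to rt
Reagents that add atoms: none
Why: Horner–Wadsworth–Emmons olefination of the α-silyloxy methyl ketone should give mainly the (E)-enamide (amide carbonyl trans to the larger CH2OSi group), the minor (Z)-isomer being removed by chromatography.

Step 2
Reactants: 3 (2E)-4-[(tert-butyldimethylsilyl)oxy]-N-methoxy-N,3-dimethylbut-2-enamide
Product: 4 (2E)-4-[(tert-butyldimethylsilyl)oxy]-3-methylbut-2-enal
Conditions: i-Bu2AlH, THF, −78 °C; aq. potassium sodium tartrate
Reagents that add atoms: none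
Why: Reduction of the Weinreb amide stops at the aldehyde through the chelated aluminium hemiaminal and leaves the alkene geometry untouched.

Step 3
Reactants: 5 ethyl 3-methylbut-2-enoate
Product: 6 tert-butyl[(1-ethoxy-3-methylbuta-1,3-dien-1-yl)oxy]dimethylsilane
Conditions: LiN(i-Pr)2, THF, −78 °C; t-BuMe2SiCl, DMPU
Reagents that add atoms: tert-butyl(chloro)dimethylsilane, CC(C)(C)[Si](C)(C)Cl
Why: γ-Deprotonation of the β,β-dimethyl enoate and O-silylation of the lithium dienolate should give the silyl dienol ether that serves as vinylogous nucleophile.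

Step 4
Reactants: 4 (2E)-4-[(tert-butyldimethylsilyl)oxy]-3-methylbut-2-enal; 6 tert-butyl[(1-ethoxy-3-methylbuta-1,3-dien-1-yl)oxy]dimethylsilane
Product: 7 ethyl (2E,5S,6E)-8-[(tert-butyldimethylsilyl)oxy]-5-hydroxy-3,7-dimethylocta-2,6-dienoate
Conditions: SiCl4, chiral binaphthyldiamine-derived bisphosphoramide (cat.), i-Pr2NEt (cat.), CH2Cl2, −78 °C; aq. NaHCO3
Reagents that add atoms: none
Why: In this Lewis-base-activated SiCl4 vinylogous Mukaiyama aldol addition the dienolate reacts at its γ-carbon to give the (2E)-enoate, and the catalyst enantiomer that directs attack on the Si face of the aldehyde sets the (5S)-carbinol.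

Step 5
Reactants: 7 ethyl (2E,5S,6E)-8-[(tert-butyldimethylsilyl)oxy]-5-hydroxy-3,7-dimethylocta-2,6-dienoate
Product: 8 ethyl (2E,5S,6E)-8-[(tert-butyldimethylsilyl)oxy]-3,7-dimethyl-5-[(triisopropylsilyl)oxy]octa-2,6-dienoate
Conditions: i-Pr3SiOTf, 2,6-lutidine, CH2Cl2, 0 °C
Reagents that add atoms: triisopropylsilyl trifluoromethanesulfonate, CC(C)[Si](OS(=O)(=O)C(F)(F)F)(C(C)C)C(C)C
Why: Silyl triflate silylation of the secondary allylic alcohol installs an ether that should survive the later removal of the primary silyl ether and be the last protecting group removed.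

Step 6
Reactants: 8 ethyl (2E,5S,6E)-8-[(tert-butyldimethylsilyl)oxy]-3,7-dimethyl-5-[(triisopropylsilyl)oxy]octa-2,6-dienoate
Product: 9 (2E,5S,6E)-8-[(tert-butyldimethylsilyl)oxy]-3,7-dimethyl-5-[(triisopropylsilyl)oxy]octa-2,6-dienoic acid
Conditions: LiOH, THF/MeOH/H2O, rt; 1 M HCl to pH 4, 0 °C
Reagents that add atoms: lithium hydroxide, [Li+].[OH-]
Why: Saponification of the ethyl ester, to which both silyl ethers and the single stereocentre are inert.

Step 7
Reactants: 9 (2E,5S,6E)-8-[(tert-butyldimethylsilyl)oxy]-3,7-dimethyl-5-[(triisopropylsilyl)oxy]octa-2,6-dienoic acid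
Product: 12 bicyclic cyclobutanone (C10 ketone; C8 methylidene; C6 OTIPS on the C10 side; C4 methyl on the bridge face; C4 CH2OTBS on the lower face), via acid chloride 10 (not isolated), via vinylketene 11 (not isolated)
Conditions: 1-chloro-N,N,2-trimethylprop-1-en-1-amine, CH2Cl2, 0 °C; then slow addition to Et3N, PhMe, 110 °C (high dilution)
Reagents that add atoms: none
Why: 1,4-Dehydrochlorination of the enoyl chloride gives a vinylketene whose intramolecular [2+2] cycloaddition to the trisubstituted alkene takes the crossed course (carbonyl carbon to the CH end, α-carbon to the fully substituted end), so that the bicyclo[3.1.1]heptanone forms with the (E)-alkene geometry translated into C4 (methyl on the bridge face) and with the alkene face chosen by allylic 1,3-strain at the silyloxy stereocentre, which sets C5 and C9.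

Step 8
Reactants: 12 bicyclic cyclobutanone (C8 methylidene)
Product: 13 bicyclic cyclobutanone with C8H–CH3 (methyl on the C4 side)
Conditions: H2 (1 atm), Pd/C (palladium on carbon), EtOAc, rt
Reagents that add atoms: none
Why: Hydrogenation of the exocyclic 1,1-disubstituted alkene, expected from the face turned away from the C4 methyl group as with β-pinene, removes the only alkene that would later compete for hydrogen-atom transfer and leaves a C8 stereocentre that is erased in the last step.

Step 9
Reactants: 13 bicyclic cyclobutanone with C8H–CH3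
Product: 14 methyl enol ether (C10=CH–OCH3; E/Z mixture)
Conditions: MeOCH2PPh3Cl, KN(SiMe3)2, THF/PhMe, 0 to 60 °C
Reagents that add atoms: (methoxymethyl)triphenylphosphonium chloride, COC[P+](c1ccccc1)(c1ccccc1)c1ccccc1.[Cl-]
Why: Wittig methoxymethylenation of the strained cyclobutanone, which cannot enolise because both α-carbons are bridgeheads, should give the enol ether as an isomer mixture of no consequence.

Step 10
Reactants: 14 methyl enol ether (C10=CH–OCH3)
Product: 16 bridged cyclic methyl acetal (C11H(OCH3)–O–C3H2; C10–H on the bridge face), via hydroxy enol ether 15 (not isolated)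
Conditions: Bu4NF, THF, 0 °C; then PPTS (cat.), PhMe (dilute), 4 Å sieves, rt to 50 °C
Reagents that add atoms: none
Why: Fluoride removes the primary silyl ether in the presence of the hindered secondary one without touching the enol ether, and the acid-catalysed intramolecular addition of the C3 hydroxyl to the enol ether (acetalisation) is possible only when C11 lies on the lower face with C3, so that reversible protonation at C10 funnels the material into the acetal with the C10 hydrogen on the bridge face.

Step 11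
Reactants: 16 bridged cyclic methyl acetal
Product: 17 bridged lactone (C11(=O)–O–C3H2)
Conditions: m-CPBA, BF3·OEt2 (cat.), CH2Cl2, 0 °C
Reagents that add atoms: 3-chloroperbenzoic acid, OOC(=O)c1cccc(Cl)c1
Why: Peracid oxidation of the cyclic methyl acetal through its oxocarbenium ion is a known oxidation of lactol ethers to lactones, and C10 cannot epimerise because a C10=C11 double bond inside the bridged ring is geometrically impossible.

Step 12
Reactants: 17 bridged lactone
Product: 18 hydroxy methyl ketone (C10–C(=O)CH3 and C4–CH2OH, both on the lower face)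
Conditions: MeLi (1.1 equiv), THF, −78 °C; aq. NH4Cl
Reagents that add atoms: methyllithium, [Li]C
Why: Mono-addition of methyllithium to the lactone, halted at the lithium hemiketal alkoxide at low temperature, should give the methyl ketone and free the C3 hydroxyl on work-up.

Step 13
Reactants: 18 hydroxy methyl ketone
Product: 19 isopropenyl alcohol (C10 isopropenyl and C4–CH2OH on the lower face)
Conditions: CH2Br2, Zn, TiCl4, THF/CH2Cl2, 0 °C to rt
Reagents that add atoms: dibromomethane, BrCBr
Why: Takai–Lombardo methylenation under non-basic conditions should convert the methyl ketone into the isopropenyl group without enolisation toward C10, whose configuration (the less stable one) must be kept.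

Step 14
Reactants: 19 isopropenyl alcohol
Product: 20 aldehyde (C4–CHO)
Conditions: DMP, NaHCO3, CH2Cl2, rt
Reagents that add atoms: none
Why: Dess–Martin oxidation of the neopentyl primary alcohol gives an aldehyde that has no α-hydrogen.

Step 15
Reactants: 20 aldehyde (C4–CHO)
Product: 21 propargylic alcohol (C4–CH(OH)–C≡CH; epimer mixture)
Conditions: HC≡CMgBr, THF, −78 to 0 °C
Reagents that add atoms: ethynylmagnesium bromide, C#C[Mg]Br
Why: Grignard 1,2-addition to the aldehyde gives a carbinol whose configuration is irrelevant because it is oxidised in the next step.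

Step 16
Reactants: 21 propargylic alcohol
Product: 22 ynone (C4–C(=O)–C≡CH)
Conditions: DMP, NaHCO3, CH2Cl2, rt
Reagents that add atoms: none
Why: Dess–Martin oxidation of the propargylic alcohol gives the non-enolisable ynone.

Step 17
Reactants: 22 ynone; 23 (4-methoxyphenyl)methanol
Product: 24 cyclisation precursor ((E)-3-[(4-methoxybenzyl)oxy]prop-2-enoyl group on C4 and isopropenyl group on C10, both on the lower face; C6 OTIPS; C8 methyl)
Conditions: PMe3 (cat.), CH2Cl2, 0 °C to rt
Reagents that add atoms: none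
Why: Phosphine-catalysed oxa-Michael addition of the alcohol to the terminal ynone should give the (E)-β-alkoxy enone, the thermodynamic isomer formed by protonation of the allenolate.

Step 18
Reactants: 24 cyclisation precursor
Product: 25 tricyclic ketone (C11–C1 bond formed; C1 OPMB; C3 ketone; C6 OTIPS)
Conditions: Fe(acac)3 (0.3 equiv), Ph(i-PrO)SiH2, THF/i-PrOH, 0 °C to rt (degassed)
Reagents that add atoms: none
Why: Fe(acac)3 and the silane form an iron hydride that transfers a hydrogen atom to the CH2 end of the 1,1-disubstituted alkene (Markovnikov), the tertiary C11 radical adds to C1, the alkoxy-bearing β-carbon of the (E)-enone, and the C2 α-keto radical is reduced by the iron to an enolate and protonated by i-PrOH. The closest known reaction type is the iron-hydride reductive coupling of unactivated alkenes with enones (Giese type), together with tin-hydride cyclisations onto β-alkoxy enones and acrylates. The seven-membered ring closes in the 7-endo-trig mode, since attack at C2 (6-exo) opposes the polarity of the acceptor. C1 is set by the face of the enone that meets C11, that is by the twist about C4–C3 with the benzyloxy group turned outside; the two twists differ only through the distant C6 and C8 substituents, so a modest preference is expected and the epimers are separated at this stage. The step needs hydrogen-atom transfer at the isopropenyl group only, which the absence of any other unactivated alkene and the push–pull character of the enol ether secure, and ring closure faster than β-scission of the cyclobutylcarbinyl radical, which is secured by the saturated C6–C8 bridge (opening C10–C5 or C10–C9 would give only an unstabilised secondary radical) and by the cis-1,3-diaxial hold of C11 and C3 on the cyclobutane, about 3 Å apart. i-PrOH as the only alcohol avoids exchange of the vinylogous ester with a primary alcohol solvent.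

Step 19
Reactants: 25 tricyclic ketone
Product: 28 α-hydroxy ketone (C2–OH trans to C1–OPMB), via enol silane 26 (not isolated), via silyloxy epoxide 27 (not isolated)
Conditions: LiN(SiMe3)2, Me3SiCl, THF, −78 °C; pentane, filtration; dimethyldioxirane, acetone/CH2Cl2, −40 °C; citric acid, MeOH, 0 °C
Reagents that add atoms: dimethyldioxirane, CC1(C)OO1
Why: In this Rubottom oxidation C2 is the only enolisable position and in situ silylation avoids β-elimination of the C1 ether, dimethyldioxirane epoxidises the enol silane on the face opposite the adjacent C1 benzyloxy group, and methanolysis gives the C2 hydroxyl trans to C1–O.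

Step 20
Reactants: 28 α-hydroxy ketone
Product: 29 C2 triethylsilyl ether
Conditions: Et3SiCl, imidazole, DMF, rt
Reagents that add atoms: chlorotriethylsilane, CC[Si](Cl)(CC)CC
Why: Silylation of the α-hydroxy ketone keeps the C2 oxygen from acyl migration during the later esterification and gives an ether that can be removed in the presence of the triisopropylsilyl ether.

Step 21
Reactants: 29 C2 triethylsilyl ether
Product: 30 β-hydroxy ketone (C1–OH free)
Conditions: DDQ, CH2Cl2/pH 7 buffer, 0 °C
Reagents that add atoms: none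
Why: Oxidative cleavage of the 4-methoxybenzyl ether by hydride abstraction and hydrolysis, under buffered conditions that should spare both silyl ethers and the β-hydroxy ketone.

Step 22
Reactants: 30 β-hydroxy ketone
Product: 31 C1,C3-diol (C3–OH cis to C2–OSiEt3 and anti to C1–OH)
Conditions: Me4NBH(OAc)3, MeCN/AcOH, −30 °C
Reagents that add atoms: none
Why: In this Evans–Saksena reduction the C1 alkoxyborohydride delivers hydride to C3 on the face of the C1 oxygen, giving the 1,3-anti diol with the C3 hydroxyl cis to the C2 silyloxy group, an outcome that attack anti to the adjacent silyloxy group also favours.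

Step 23
Reactants: 31 C1,C3-diol; 32 angelic acid ((2Z)-2-methylbut-2-enoic acid), of which two equivalents are consumed, one per hydroxyl group
Product: 34 C1,C3-bis-angelate (C2 OSiEt3; C6 OTIPS), via mixed anhydride 33 (not isolated)
Conditions: 32 (excess), 2,4,6-trichlorobenzoyl chloride (excess), Et3N, PhMe, rt; then 31, 80 °C
Reagents that add atoms: angelic acid (the second equivalent of 32), C/C=C(/C)C(=O)O
Why: Yamaguchi mixed-anhydride esterification, the standard way to acylate hindered alcohols with angelic acid without isomerisation to the tiglate (no DMAP, no acid chloride), should esterify both hydroxyl groups, each taking one angeloyl group from one molecule of the mixed anhydride.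

Step 24
Reactants: 34 C1,C3-bis-angelate
Product: 35 C2 alcohol
Conditions: HF·pyridine, pyridine, THF, 0 °C
Reagents that add atoms: none
Why: Fluoride cleaves the triethylsilyl ether selectively in the presence of the triisopropylsilyl ether under weakly acidic conditions that do not promote acyl migration.

Step 25
Reactants: 35 C2 alcohol
Product: 36 C2 acetate
Conditions: Ac2O, pyridine, DMAP (cat.), CH2Cl2, rt
Reagents that add atoms: acetic anhydride, CC(=O)OC(C)=O
Why: Acetylation of the remaining secondary alcohol by nucleophilic catalysis.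

Step 26
Reactants: 36 C2 acetate
Product: 37 C6 alcohol
Conditions: HF·pyridine (excess), THF/MeCN, rt to 40 °C
Reagents that add atoms: none
Why: Fluoride cleavage of the triisopropylsilyl ether under non-basic conditions should leave the three esters in place.

Step 27
Reactants: 37 C6 alcohol
Product: 39 target triester (C6 ketone; C7=C8 enone), via saturated ketone 38 (not isolated)
Conditions: IBX, DMSO/PhF, 75 °C
Reagents that add atoms: none
Why: IBX oxidises the C6 alcohol to the ketone and then dehydrogenates it through its enol, which can form only toward C7 because C5 is a bridgehead, so the C7=C8 enone results and the auxiliary C6 and C8 stereocentres disappear.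

Compound list

1 | 1-[(tert-butyldimethylsilyl)oxy]propan-2-one | CC(=O)CO[Si](C)(C)C(C)(C)C | starting material
2 | diethyl {2-[methoxy(methyl)amino]-2-oxoethyl}phosphonate | CCOP(=O)(OCC)CC(=O)N(C)OC | starting material
3 | (2E)-4-[(tert-butyldimethylsilyl)oxy]-N-methoxy-N,3-dimethylbut-2-enamide | CON(C)C(=O)/C=C(\C)CO[Si](C)(C)C(C)(C)C | intermediate
4 | (2E)-4-[(tert-butyldimethylsilyl)oxy]-3-methylbut-2-enal | O=C/C=C(\C)CO[Si](C)(C)C(C)(C)C | intermediate
5 | ethyl 3-methylbut-2-enoate | CCOC(=O)C=C(C)C | starting material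
6 | tert-butyl[(1-ethoxy-3-methylbuta-1,3-dien-1-yl)oxy]dimethylsilane | CCOC(=CC(C)=C)O[Si](C)(C)C(C)(C)C | intermediate
7 | ethyl (2E,5S,6E)-8-[(tert-butyldimethylsilyl)oxy]-5-hydroxy-3,7-dimethylocta-2,6-dienoate | CCOC(=O)/C=C(\C)C[C@H](O)/C=C(\C)CO[Si](C)(C)C(C)(C)C | intermediate
8 | ethyl (2E,5S,6E)-8-[(tert-butyldimethylsilyl)oxy]-3,7-dimethyl-5-[(triisopropylsilyl)oxy]octa-2,6-dienoate | CCOC(=O)/C=C(\C)C[C@H](O[Si](C(C)C)(C(C)C)C(C)C)/C=C(\C)CO[Si](C)(C)C(C)(C)C | intermediate
9 | (2E,5S,6E)-8-[(tert-butyldimethylsilyl)oxy]-3,7-dimethyl-5-[(triisopropylsilyl)oxy]octa-2,6-dienoic acid | OC(=O)/C=C(\C)C[C@H](O[Si](C(C)C)(C(C)C)C(C)C)/C=C(\C)CO[Si](C)(C)C(C)(C)C | intermediate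
10 | acid chloride of 9 | ClC(=O)/C=C(\C)C[C@H](O[Si](C(C)C)(C(C)C)C(C)C)/C=C(\C)CO[Si](C)(C)C(C)(C)C | intermediate (not isolated)
11 | vinylketene, (5S,6E)-8-[(tert-butyldimethylsilyl)oxy]-7-methyl-3-methylidene-5-[(triisopropylsilyl)oxy]octa-1,6-dien-1-one | O=C=CC(=C)C[C@H](O[Si](C(C)C)(C(C)C)C(C)C)/C=C(\C)CO[Si](C)(C)C(C)(C)C | intermediate (not isolated)
12 | bicyclic cyclobutanone (C10 ketone; C8 methylidene; C6 OTIPS; C4 CH3 on the bridge face, CH2OTBS on the lower face) | CC(C)(C)[Si](C)(C)OC[C@@]1(C)[C@@H]2[C@@H](O[Si](C(C)C)(C(C)C)C(C)C)CC(=C)[C@H]1C2=O | intermediate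
13 | bicyclic cyclobutanone with C8H–CH3 | CC(C)(C)[Si](C)(C)OC[C@@]1(C)[C@@H]2[C@@H](O[Si](C(C)C)(C(C)C)C(C)C)C[C@H](C)[C@H]1C2=O | intermediate
14 | methyl enol ether (C10=CH–OCH3) | CC(C)(C)[Si](C)(C)OC[C@@]1(C)[C@@H]2[C@@H](O[Si](C(C)C)(C(C)C)C(C)C)C[C@H](C)[C@H]1C2=COC | intermediate
15 | hydroxy enol ether (C4–CH2OH; C10=CH–OCH3) | OC[C@@]1(C)[C@@H]2[C@@H](O[Si](C(C)C)(C(C)C)C(C)C)C[C@H](C)[C@H]1C2=COC | intermediate (not isolated)
16 | bridged cyclic methyl acetal (anomer mixture) | COC1OC[C@@]2(C)[C@@H]3[C@@H](O[Si](C(C)C)(C(C)C)C(C)C)C[C@H](C)[C@H]2[C@@H]31 | intermediate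
17 | bridged lactone | O=C1OC[C@@]2(C)[C@@H]3[C@@H](O[Si](C(C)C)(C(C)C)C(C)C)C[C@H](C)[C@H]2[C@@H]31 | intermediate
18 | hydroxy methyl ketone (may close reversibly to its hemiketal) | OC[C@@]1(C)[C@@H]2[C@@H](O[Si](C(C)C)(C(C)C)C(C)C)C[C@H](C)[C@H]1[C@@H]2C(C)=O | intermediate
19 | isopropenyl alcohol | OC[C@@]1(C)[C@@H]2[C@@H](O[Si](C(C)C)(C(C)C)C(C)C)C[C@H](C)[C@H]1[C@@H]2C(C)=C | intermediate
20 | aldehyde (C4–CHO) | O=C[C@@]1(C)[C@@H]2[C@@H](O[Si](C(C)C)(C(C)C)C(C)C)C[C@H](C)[C@H]1[C@@H]2C(C)=C | intermediate
21 | propargylic alcohol (carbinol epimers) | C#CC(O)[C@@]1(C)[C@@H]2[C@@H](O[Si](C(C)C)(C(C)C)C(C)C)C[C@H](C)[C@H]1[C@@H]2C(C)=C | intermediate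
22 | ynone | C#CC(=O)[C@@]1(C)[C@@H]2[C@@H](O[Si](C(C)C)(C(C)C)C(C)C)C[C@H](C)[C@H]1[C@@H]2C(C)=C | intermediate
23 | (4-methoxyphenyl)methanol | COc1ccc(CO)cc1 | starting material
24 | cyclisation precursor (C4 (E)-β-(4-methoxybenzyloxy) enone; C10 isopropenyl; C6 OTIPS) | COc1ccc(cc1)CO/C=C/C(=O)[C@@]2(C)[C@@H]3[C@@H](O[Si](C(C)C)(C(C)C)C(C)C)C[C@H](C)[C@H]2[C@@H]3C(C)=C | intermediate
25 | tricyclic ketone (C1 OPMB; C3 ketone; C6 OTIPS) | COc1ccc(cc1)CO[C@@H]1CC(=O)[C@@]2(C)[C@@H]3[C@@H](O[Si](C(C)C)(C(C)C)C(C)C)C[C@H](C)[C@H]2[C@@H]3C1(C)C | intermediate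
26 | C2=C3 trimethylsilyl enol ether | COc1ccc(cc1)CO[C@@H]1C=C(O[Si](C)(C)C)[C@@]2(C)[C@@H]3[C@@H](O[Si](C(C)C)(C(C)C)C(C)C)C[C@H](C)[C@H]2[C@@H]3C1(C)C | intermediate (not isolated)
27 | C2–C3 silyloxy epoxide (oxygen trans to C1–OPMB) | COc1ccc(cc1)CO[C@@H]1[C@H]2O[C@@]2(O[Si](C)(C)C)[C@@]3(C)[C@@H]4[C@@H](O[Si](C(C)C)(C(C)C)C(C)C)C[C@H](C)[C@H]3[C@@H]4C1(C)C | intermediate (not isolated)
28 | α-hydroxy ketone (C2–OH) | COc1ccc(cc1)CO[C@@H]1[C@@H](O)C(=O)[C@@]2(C)[C@@H]3[C@@H](O[Si](C(C)C)(C(C)C)C(C)C)C[C@H](C)[C@H]2[C@@H]3C1(C)C | intermediate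
29 | C2 triethylsilyl ether | COc1ccc(cc1)CO[C@@H]1[C@@H](O[Si](CC)(CC)CC)C(=O)[C@@]2(C)[C@@H]3[C@@H](O[Si](C(C)C)(C(C)C)C(C)C)C[C@H](C)[C@H]2[C@@H]3C1(C)C | intermediate
30 | β-hydroxy ketone (C1–OH) | O[C@@H]1[C@@H](O[Si](CC)(CC)CC)C(=O)[C@@]2(C)[C@@H]3[C@@H](O[Si](C(C)C)(C(C)C)C(C)C)C[C@H](C)[C@H]2[C@@H]3C1(C)C | intermediate
31 | C1,C3-diol | O[C@@H]1[C@@H](O[Si](CC)(CC)CC)[C@@H](O)[C@@]2(C)[C@@H]3[C@@H](O[Si](C(C)C)(C(C)C)C(C)C)C[C@H](C)[C@H]2[C@@H]3C1(C)C | intermediate
32 | angelic acid, (2Z)-2-methylbut-2-enoic acid | C/C=C(/C)C(=O)O | starting material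
33 | angelic 2,4,6-trichlorobenzoic anhydride | C/C=C(/C)C(=O)OC(=O)c1c(Cl)cc(Cl)cc1Cl | intermediate (not isolated)
34 | C1,C3-bis-angelate (C2 OSiEt3; C6 OTIPS) | C/C=C(/C)C(=O)O[C@@H]1[C@@H](O[Si](CC)(CC)CC)[C@@H](OC(=O)/C(C)=C\C)[C@@]2(C)[C@@H]3[C@@H](O[Si](C(C)C)(C(C)C)C(C)C)C[C@H](C)[C@H]2[C@@H]3C1(C)C | intermediate
35 | C2 alcohol | C/C=C(/C)C(=O)O[C@@H]1[C@@H](O)[C@@H](OC(=O)/C(C)=C\C)[C@@]2(C)[C@@H]3[C@@H](O[Si](C(C)C)(C(C)C)C(C)C)C[C@H](C)[C@H]2[C@@H]3C1(C)C | intermediate
36 | C2 acetate | C/C=C(/C)C(=O)O[C@@H]1[C@@H](OC(C)=O)[C@@H](OC(=O)/C(C)=C\C)[C@@]2(C)[C@@H]3[C@@H](O[Si](C(C)C)(C(C)C)C(C)C)C[C@H](C)[C@H]2[C@@H]3C1(C)C | intermediate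
37 | C6 alcohol | C/C=C(/C)C(=O)O[C@@H]1[C@@H](OC(C)=O)[C@@H](OC(=O)/C(C)=C\C)[C@@]2(C)[C@@H]3[C@@H](O)C[C@H](C)[C@H]2[C@@H]3C1(C)C | intermediate
38 | saturated C6 ketone | C/C=C(/C)C(=O)O[C@@H]1[C@@H](OC(C)=O)[C@@H](OC(=O)/C(C)=C\C)[C@@]2(C)[C@@H]3C(=O)C[C@H](C)[C@H]2[C@@H]3C1(C)C | intermediate (not isolated)
39 | target triester | C/C=C(/C)C(=O)O[C@@H]1[C@@H](OC(C)=O)[C@@H](OC(=O)/C(C)=C\C)[C@@]2(C)[C@@H]3C(=O)C=C(C)[C@H]2[C@@H]3C1(C)C | target

Total step count: 27 steps. Longest linear sequence: 26 steps (from 1 through steps 1, 2 and 4 to 27).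

Steps most likely to fail

Step 18. The ring closure may show poor facial selectivity at C1, because the side of the molecule on which the ring forms is close to mirror-symmetric and only the distant C6 and C8 groups break that symmetry. Ring opening of the C11 radical by β-scission is a second loss channel that lowers the yield but does not change the approach. The fallback sets out from 24 and comes back at 25. The cyclisation is run as in step 18 without regard to C1, and the mixture of 25 and its C1 epimer F1 is treated with DBU (PhMe, 60 °C), which eliminates 4-methoxybenzyl alcohol from both and converges on the cycloheptenone F2 (C1=C2–C3=O). Copper-catalysed conjugate borylation (CuCl, NaOt-Bu, a chiral bisphosphine whose enantiomer is chosen for the C1 configuration of 25, B2pin2, MeOH, THF) then sets C1 under catalyst control and gives the β-boryl ketone F3. Oxidation with NaBO3 gives the β-hydroxy ketone F4 with retention. Etherification with 4-methoxybenzyl 2,2,2-trichloroacetimidate and La(OTf)3 (cat.) in PhMe returns 25.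

Step 7. Ketene dimerisation or oligomerisation may outrun the intramolecular cycloaddition, since the alkene carries two allylic silyloxy groups and is less nucleophilic than a plain trisubstituted alkene, and facial discrimination by the silyloxy stereocentre may erode at 110 °C. The fallback sets out from 8 and comes back at 13; it replaces the ketene by a more electrophilic keteniminium ion. Copper hydride 1,4-reduction of the enoate (Cu(OAc)2, p-tol-BINAP of the enantiomer that gives the C8 configuration of 13, polymethylhydrosiloxane, t-BuOH, PhMe) gives the saturated ester F5. Aminolysis with pyrrolidine and AlMe3 gives the pyrrolidine amide F6. Tf2O and 2,4,6-collidine in 1,2-dichloroethane at 80 °C generate the keteniminium triflate F7, which undergoes the same crossed [2+2] cycloaddition to the cyclobutaniminium triflate F8. Aqueous NaHCO3 hydrolyses F8 to 13.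

Step 23. Acylation of the two neopentyl-type hydroxyl groups may stay incomplete, and forcing conditions may isomerise the (Z)-enoate to the tiglate. The fallback sets out from 31 and comes back at 34; it builds the (Z)-alkenes after the ester bonds. Acylation of both hydroxyl groups with two equivalents of 2-[bis(2,2,2-trifluoroethoxy)phosphoryl]propanoic acid and DCC (DMAP cat., CH2Cl2), which proceeds through a small phosphonoketene, gives the bis-phosphonate F9. Twofold Still–Gennari olefination of F9 with acetaldehyde (KN(SiMe3)2, 18-crown-6, THF, −78 °C) gives 34.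

Further compounds

F1 | step 18 | C1 epimer of 25 | COc1ccc(cc1)CO[C@H]1CC(=O)[C@@]2(C)[C@@H]3[C@@H](O[Si](C(C)C)(C(C)C)C(C)C)C[C@H](C)[C@H]2[C@@H]3C1(C)C
F2 | step 18 | cycloheptenone (C1=C2–C3=O) | C1=CC(=O)[C@@]2(C)[C@@H]3[C@@H](O[Si](C(C)C)(C(C)C)C(C)C)C[C@H](C)[C@H]2[C@@H]3C1(C)C
F3 | step 18 | β-boryl ketone (C1–Bpin) | CC1(C)OB(OC1(C)C)[C@@H]2CC(=O)[C@@]3(C)[C@@H]4[C@@H](O[Si](C(C)C)(C(C)C)C(C)C)C[C@H](C)[C@H]3[C@@H]4C2(C)C
F4 | step 18 | β-hydroxy ketone (C1–OH, C3 ketone) | O[C@@H]1CC(=O)[C@@]2(C)[C@@H]3[C@@H](O[Si](C(C)C)(C(C)C)C(C)C)C[C@H](C)[C@H]2[C@@H]3C1(C)C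
F5 | step 7 | saturated ester (2,3-dihydro-8) | CCOC(=O)C[C@@H](C)C[C@H](O[Si](C(C)C)(C(C)C)C(C)C)/C=C(\C)CO[Si](C)(C)C(C)(C)C
F6 | step 7 | pyrrolidine amide | O=C(C[C@@H](C)C[C@H](O[Si](C(C)C)(C(C)C)C(C)C)/C=C(\C)CO[Si](C)(C)C(C)(C)C)N1CCCC1
F7 | step 7 | keteniminium triflate | C1CC[N+](=C=C[C@@H](C)C[C@H](O[Si](C(C)C)(C(C)C)C(C)C)/C=C(\C)CO[Si](C)(C)C(C)(C)C)C1.[O-]S(=O)(=O)C(F)(F)F
F8 | step 7 | cyclobutaniminium triflate (C10=N+ pyrrolidinium) | CC(C)(C)[Si](C)(C)OC[C@@]1(C)[C@@H]2[C@@H](O[Si](C(C)C)(C(C)C)C(C)C)C[C@H](C)[C@H]1C2=[N+]1CCCC1.[O-]S(=O)(=O)C(F)(F)F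
F9 | step 23 | C1,C3-bis{2-[bis(2,2,2-trifluoroethoxy)phosphoryl]propanoate} | CC(C(=O)O[C@@H]1[C@@H](O[Si](CC)(CC)CC)[C@@H](OC(=O)C(C)P(=O)(OCC(F)(F)F)OCC(F)(F)F)[C@@]2(C)[C@@H]3[C@@H](O[Si](C(C)C)(C(C)C)C(C)C)C[C@H](C)[C@H]2[C@@H]3C1(C)C)P(=O)(OCC(F)(F)F)OCC(F)(F)F
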